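The data were generated by integration with made-up constants, and the scatter is random.

A closed, stirred vessel at constant volume and temperature holds starting material, and the flask is to be read after 2.5 d.

| flask | starting material | remark | time |
|---|---|---|---|
| birch | 0.60 M | run made earlier |  |
| maple | 2.4 M | run made earlier |  |
| flask | 1.2 M |  | 2.5 d |

| run | time / h | starting material / % | target / % | intermediate B / % | side product / % |
|---|---|---|---|---|---|
| birch | 10.0 | 0.9 | 71.1 | 25.2 | 2.4 |
| birch | 20.0 | 0 | 73.5 | 25.0 | 2.2 |
| birch | 30.0 | 0 | 74.5 | 24.0 | 1.9 |
| birch | 40.0 | 0.9 | 74.1 | 24.7 | 0.7 |
| birch | 50.0 | 0 | 74.9 | 24.0 | 1.3 |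
| maple | 10.0 | 1.6 | 67.1 | 23.6 | 5.1 |
| maple | 20.0 | 0.5 | 72.6 | 24.6 | 5.7 |
| maple | 30.0 | 0.7 | 71.2 | 23.7 | 4.5 |
| maple | 40.0 | 0.4 | 71.5 | 23.5 | 5.7 |
| maple | 50.0 | 0.2 | 70.8 | 24.1 | 4.3 |

(standard deviation of a reading: 0.5 percentage points)

- in percentages every species weighs as the starting material in it: one side product counts as two
- the reaction counts as stopped when no species that holds the starting material changes by six tenths of a point or more over the second half of the time

* at 2.5 d, what has stopped the reaction, if anything has (it is still moving / all of the starting material has reacted / forward and back rates have come level)
* how much of the starting material has reacted by 2.5 d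
* how much target there is at 2.5 d, in percent of the starting material charged
* how much intermediate B there is at 2.5 d, in percent of the starting material charged
* how much side product there is at 2.5 d, in percent of the starting material charged

From 20.0 h on, no reading of starting material in either run exceeds 0.9%, and the flask is read later than the last reading, so this reckoning takes the flask's starting material as used up.

What remains open is the fraction left, the share of the charge outside side product. Side product averages 1.70% in the birch run and 5.06% in the maple run. The logarithm of the inverse fraction left, per molar of charge, then reads 0.0286 L mol⁻¹ and 0.0216 L mol⁻¹. If this number does not rise with charge, the maple run gives the flask a floor of 2.56% side product and the birch run a ceiling of 3.37%.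

The ceiling is the weaker bound: both means carry the same scatter, but the birch value divides it by a charge 4.00 times smaller. Weighting by the squared charge gives 0.0220 L mol⁻¹, the loss number, and so 2.61% side product. From 20.0 h on, target over intermediate B reads 3.01, which splits the rest into 73.1% target and 24.3% intermediate B.

The forecast says all of the starting material has reacted, with 99.8% reacted, 73% target, 24.1% intermediate B and 2.9% side product, this last figure inside the bracket, its ground being “Interpolating to 1.2 M gives about 3%”.

At 2.5 d in the flask all of the starting material has reacted, with 100% reacted, 73.0% target, 24.3% intermediate B and 2.65% side product, this last figure also inside the bracket.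

    starting material → intermediate A (k = 1.18 × 10⁻⁴ s⁻¹)
    intermediate A → intermediate B (k = 2.29 × 10⁻⁴ s⁻¹)
    intermediate B ⇌ target (K = 3.00, k = 2.18 × 10⁻⁴ s⁻¹)
    starting material + intermediate B → side product (k = 8.80 × 10⁻⁶ L mol⁻¹ s⁻¹)

At 0.0669 d the flask's intermediate B passes into target, forward step alone, 41 times faster than it passes with starting material into side product. The loss number 0.0220 L mol⁻¹ gave this flask 2.61% side product against the 2.65% it holds. For the neighbour charged with 0.48 M it gives 1.05%, and at 2.50 d that neighbour holds 1.08%.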